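**Plan**
1. Retrosynthesis: after removal of the protecting groups, ring C is cut at O1–C2 and C2–C3 (benzoyl chloride supplies C2 and ring B) and at C3–C4 (a MOM-oxymethyl anion supplies C3), which leaves a C4a aldehyde whose carbon is C4.
2. Ring A is then cut at C8–C8a, C6–C7 and C4a–C8a. The enabling feature is that ring A is a phloroglucinol ring whose C8 carries the stereogenic methine and lies between the oxygen-bearing C7 and C8a: C8 and C7 are the two carbons of a siloxyalkyne, while C8a, C6, C5(OEt) and C4a are C1–C4 of 3-ethoxycyclobutenone.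
3. The bond between the methine and the alkyne is cut last, back to a vanillin-derived aryl vinyl carbinol and a silylacetylene.
4. Forward: the stereocentre is made first, the acetylide is oxidised to the siloxyalkyne, ring A is built around the stereocentre by benzannulation, and ring C is closed last (formylation, one-carbon extension, C-benzoylation, cyclodehydration); ring B arrives intact.
5. Stereochemistry: the single (R) centre comes from an enantioconvergent iridium-catalysed allylic alkynylation with a chiral phosphoramidite–olefin ligand; no bond to it changes afterwards, and later steps avoid conditions that would remove its proton.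

Key step: step 7

Assumption: the (R)-configured phosphoramidite–olefin ligand is taken to give the (R)-enyne 8 in step 4; if the sense of induction is the opposite, its enantiomer is used and nothing else changes.
Abbreviations: Ar = 3-methoxy-4-(triisopropylsilyloxy)phenyl; TIPS = triisopropylsilyl; MOM = methoxymethyl.

Step 1
Reactants: 1 vanillin
Product: 2 3-methoxy-4-(triisopropylsilyloxy)benzaldehyde
Conditions: TIPSCl, imidazole, DMF, rt
Reagents that add atoms: chlorotriisopropylsilane, CC(C)[Si](Cl)(C(C)C)C(C)C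
Why: Imidazole-mediated O-silylation of a phenol is routine, and the bulky silyl ether keeps the acidic hydroxyl out of the Grignard and iridium steps.

Step 2
Reactants: 2 3-methoxy-4-(triisopropylsilyloxy)benzaldehyde
Product: 3 rac-1-Ar-prop-2-en-1-ol
Conditions: CH2=CHMgBr, THF, −78 → 0 °C; H2O
Reagents that add atoms: vinylmagnesium bromide, C=C[Mg]Br
Why: Grignard 1,2-addition to an aryl aldehyde gives the branched aryl vinyl carbinol, deliberately as the racemate because the next step is enantioconvergent.

Step 3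
Reactants: 4 ethynyltrimethylsilane
Product: 7 potassium trifluoro[(trimethylsilyl)ethynyl]borate, via lithium (trimethylsilyl)acetylide 5 (not isolated), via lithium alkynyltrimethoxyborate 6 (not isolated)
Conditions: n-BuLi, THF, −78 °C; B(OMe)3, −78 → −20 °C; aq. KHF2, rt
Reagents that add atoms: trimethyl borate, COB(OC)OC; potassium hydrogen difluoride, F.[F-].[K+]
Why: Standard preparation of a potassium alkynyltrifluoroborate, in which the lithium acetylide adds to the borate ester and aqueous KHF2 exchanges methoxide for fluoride to give an air-stable salt.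

Step 4
Reactants: 3 rac-1-Ar-prop-2-en-1-ol; 7 potassium trifluoro[(trimethylsilyl)ethynyl]borate
Product: 8 (R)-trimethyl(3-Ar-pent-4-en-1-yn-1-yl)silane
Conditions: [Ir(cod)Cl]2 (cat.), (R)-BINOL-derived dibenzazepine phosphoramidite–olefin ligand (cat.), KHF2, CF3CO2H, n-Bu4NBr (cat.), 1,4-dioxane, rt
Reagents that add atoms: none
Why: Iridium-catalysed enantioconvergent allylic substitution of a racemic branched allylic alcohol with an alkynyltrifluoroborate: acid-assisted ionisation gives an Ir(π-allyl) complex of the chiral ligand, and the alkynyl group is transferred to the aryl-bearing terminus on the face the ligand leaves open, which sets the (R) stereocentre and keeps the vinyl group terminal.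

Step 5
Reactants: 8 (R)-trimethyl(3-Ar-pent-4-en-1-yn-1-yl)silane
Product: 9 (S)-2-methoxy-4-(pent-1-en-4-yn-3-yl)phenol
Conditions: TBAF, AcOH, THF, 0 °C → rt
Reagents that add atoms: none
Why: Fluoride-induced protodesilylation removes the alkynyl SiMe3 group and the aryl silyl ether together (any phenol already freed by HF in step 4 converges here), and the acetic acid buffer should keep the base-sensitive skipped enyne from isomerising to the allene; the descriptor becomes S only because ethynyl ranks below aryl.

Step 6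
Reactants: 9 (S)-2-methoxy-4-(pent-1-en-4-yn-3-yl)phenol
Product: 12 (R)-triisopropyl[(3-Ar-pent-4-en-1-yn-1-yl)oxy]silane, via dilithium phenoxide acetylide 10 (not isolated), via dilithium phenoxide ynolate 11 (not isolated)
Conditions: n-BuLi (2.0 equiv), THF, −78 °C; LiOOt-Bu (from t-BuOOH, LiHMDS), −78 → 0 °C; TIPSOTf, −78 → 0 °C
Reagents that add atoms: tert-butyl hydroperoxide, CC(C)(C)OO; triisopropylsilyl trifluoromethanesulfonate, CC(C)[Si](OS(=O)(=O)C(F)(F)F)(C(C)C)C(C)C
Why: Electrophilic oxygenation of a lithium acetylide with lithium tert-butyl peroxide gives the lithium ynolate, which the bulky silyl triflate traps on oxygen as the ynol silyl ether; carrying the aryl group as its para-lithium phenoxide makes it a poor carbanion-stabilising group, so the propargylic, allylic and benzylic proton should not be removed by the acetylide, and the same reagent re-silylates the phenoxide.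

Step 7
Reactants: 12 (R)-triisopropyl[(3-Ar-pent-4-en-1-yn-1-yl)oxy]silane; 13 3-ethoxycyclobut-2-en-1-one
Product: 18 (R)-5-ethoxy-2-(1-Ar-allyl)-3-(triisopropylsilyloxy)phenol, via (1-ethoxyvinyl)ketene 14 (not isolated), via 4-vinylcyclobutenone adduct 15 (not isolated), via dienylketene 16 (not isolated), via cyclohexa-2,4-dienone 17 (not isolated)
Conditions: 13 (1.5 equiv), toluene, 80 → 110 °C, sealed tube, argon
Reagents that add atoms: none
Why: Heating opens cyclobutenone 13 by 4π electrocyclic ring opening to ketene 14, whose carbonyl carbon bonds to the nucleophilic, methine-bearing carbon of the siloxyalkyne (C8–C8a) while its α-carbon bonds to the silyloxy-bearing carbon (C6–C7) in a ketene–alkyne [2+2] cycloaddition that gives 15. A second 4π opening gives the (E)-dienylketene 16, which closes ring A by thermal disrotatory 6π electrocyclisation (C4a–C8a) to dienone 17, and this tautomerises to phenol 18. The closest known reaction type is the Danheiser benzannulation of cyclobutenones with trialkylsilyloxyalkynes, which gives resorcinol monosilyl ethers. No new stereocentre is created, and the existing methine should pass through unchanged because no bond to it is made or broken and the medium is neutral and aprotic. The selectivity needed is regiochemical: the free hydroxyl must end up next to the methine carbon (future O1 and C8), the silyl ether at C7 and the ethyl ether at C5, with C4a as the only free ortho carbon; this is secured by the polarisation of the ynol ether in the [2+2] step and by the fixed position of the ethoxy group on C3 of the cyclobutenone.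

Step 8
Reactants: 18 (R)-5-ethoxy-2-(1-Ar-allyl)-3-(triisopropylsilyloxy)phenol
Product: 20 (R)-6-ethoxy-2-hydroxy-3-(1-Ar-allyl)-4-(triisopropylsilyloxy)benzaldehyde, via ortho-hydroxymethyl phenol 19 (not isolated)
Conditions: MgCl2, Et3N, (CH2O)n, THF, reflux
Reagents that add atoms: paraformaldehyde (formaldehyde unit), C=O
Why: Magnesium-mediated ortho-formylation (Casnati–Skattebøl reaction): the magnesium phenoxide delivers formaldehyde to the only free ortho carbon, C4a between the hydroxyl and the ethoxy group, and the benzylic alkoxide 19 is oxidised by a second formaldehyde through hydride transfer, while triethylamine is far too weak a base to touch the methine.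

Step 9
Reactants: 20 (R)-6-ethoxy-2-hydroxy-3-(1-Ar-allyl)-4-(triisopropylsilyloxy)benzaldehyde
Product: 21 1-[6-ethoxy-2-hydroxy-3-((R)-1-Ar-allyl)-4-(triisopropylsilyloxy)phenyl]-2-(methoxymethoxy)ethan-1-ol (both carbinol epimers)
Conditions: NaH, THF, 0 °C; then LiCH2OMOM (from Bu3SnCH2OMOM, n-BuLi), THF, −78 °C; pH 7 buffer
Reagents that add atoms: tributyl[(methoxymethoxy)methyl]stannane, CCCC[Sn](CCCC)(CCCC)COCOC
Why: Tin–lithium exchange gives an α-alkoxymethyllithium (a hydroxymethyl anion equivalent) that adds 1,2 to the aldehyde at −78 °C; the phenol is converted into its sodium salt beforehand so that the substrate meets only a small excess of alkyllithium, and the new carbinol centre is of no consequence because it is oxidised in step 10.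

Step 10
Reactants: 21 1-[6-ethoxy-2-hydroxy-3-((R)-1-Ar-allyl)-4-(triisopropylsilyloxy)phenyl]-2-(methoxymethoxy)ethan-1-ol
Product: 22 1-[6-ethoxy-2-hydroxy-3-((R)-1-Ar-allyl)-4-(triisopropylsilyloxy)phenyl]-2-(methoxymethoxy)ethan-1-one
Conditions: activated MnO2, CH2Cl2, rt (21 used without purification)
Reagents that add atoms: none
Why: Manganese dioxide oxidises benzylic alcohols selectively, so the electron-rich secondary benzylic alcohol should become the chelated o-hydroxyaryl ketone while phenol, silyl ethers, acetal and terminal alkene are left alone; using 21 crude limits its loss by o-quinone methide formation.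

Step 11
Reactants: 22 1-[6-ethoxy-2-hydroxy-3-((R)-1-Ar-allyl)-4-(triisopropylsilyloxy)phenyl]-2-(methoxymethoxy)ethan-1-one
Product: 24 1-[6-ethoxy-2-hydroxy-3-((R)-1-Ar-allyl)-4-(triisopropylsilyloxy)phenyl]-2-(methoxymethoxy)-3-phenylpropane-1,3-dione, via dilithium phenoxide enolate 23 (not isolated)
Conditions: LiHMDS (3.2 equiv), THF, −78 °C; BzCl, −78 °C → rt; aq. NH4Cl
Reagents that add atoms: benzoyl chloride, O=C(Cl)c1ccccc1
Why: One-pot form of the Baker–Venkataraman diketone synthesis, in which the dilithium phenoxide–enolate of the o-hydroxyaryl ketone is benzoylated on carbon; the ketone CH2 is many pK units more acidic than the diarylallyl methine, so a hindered amide base at low temperature should leave the stereocentre alone.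

Step 12
Reactants: 24 1-[6-ethoxy-2-hydroxy-3-((R)-1-Ar-allyl)-4-(triisopropylsilyloxy)phenyl]-2-(methoxymethoxy)-3-phenylpropane-1,3-dione
Product: 26 5-ethoxy-3-hydroxy-8-[(R)-1-Ar-allyl]-2-phenyl-7-(triisopropylsilyloxy)-4H-chromen-4-one, via 3-(methoxymethoxy)flavone 25 (not isolated)
Conditions: HCl (3 M in MeOH), THF, 45 °C
Reagents that add atoms: none
Why: Acid-catalysed cyclodehydration of an o-hydroxyaryl 1,3-diketone: the phenol adds to the benzoyl carbonyl (6-exo-trig hemiketal), water is lost to give the pyranone ring, and the same methanolic acid cleaves the MOM acetal to the flavonol, conditions that aryl triisopropylsilyl ethers and a monosubstituted alkene should tolerate.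

Step 13
Reactants: 26 5-ethoxy-3-hydroxy-8-[(R)-1-Ar-allyl]-2-phenyl-7-(triisopropylsilyloxy)-4H-chromen-4-one
Product: 27 3,5-dihydroxy-8-[(R)-1-Ar-allyl]-2-phenyl-7-(triisopropylsilyloxy)-4H-chromen-4-one
Conditions: BCl3 (4 equiv), CH2Cl2, −78 → 0 °C; H2O
Reagents that add atoms: none
Why: Chelation-controlled Lewis-acid dealkylation: boron held between the C4 carbonyl oxygen and O5 activates only the peri ethyl ether for attack by chloride, so the guaiacyl methyl ether and both silyl ethers should survive, and with O7 still silylated no phenol is available to add across the neighbouring alkene.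

Step 14
Reactants: 27 3,5-dihydroxy-8-[(R)-1-Ar-allyl]-2-phenyl-7-(triisopropylsilyloxy)-4H-chromen-4-one
Product: 28 3,5,7-trihydroxy-8-[(R)-1-(4-hydroxy-3-methoxyphenyl)allyl]-2-phenyl-4H-chromen-4-one (CNP0417789.1)
Conditions: TBAF, AcOH, THF, 0 °C → rt
Reagents that add atoms: none
Why: Fluoride cleavage of the two aryl silyl ethers under acetic acid buffering should release the target without exposing the oxidation-prone polyphenolic flavonol or the methine to free base.

**Compound list**
1 | vanillin (4-hydroxy-3-methoxybenzaldehyde) | COc1cc(C=O)ccc1O | starting material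
2 | 3-methoxy-4-(triisopropylsilyloxy)benzaldehyde | COc1cc(C=O)ccc1O[Si](C(C)C)(C(C)C)C(C)C | intermediate
3 | rac-1-[3-methoxy-4-(triisopropylsilyloxy)phenyl]prop-2-en-1-ol (racemate) | C=CC(O)c1ccc(O[Si](C(C)C)(C(C)C)C(C)C)c(OC)c1 | intermediate
4 | ethynyltrimethylsilane | C#C[Si](C)(C)C | starting material
5 | lithium (trimethylsilyl)acetylide (formed in the flask) | [Li+].[C-]#C[Si](C)(C)C | intermediate
6 | lithium trimethoxy[(trimethylsilyl)ethynyl]borate (formed in the flask) | [Li+].CO[B-](OC)(OC)C#C[Si](C)(C)C | intermediate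
7 | potassium trifluoro[(trimethylsilyl)ethynyl]borate | [K+].F[B-](F)(F)C#C[Si](C)(C)C | intermediate
8 | (R)-{3-[3-methoxy-4-(triisopropylsilyloxy)phenyl]pent-4-en-1-yn-1-yl}trimethylsilane | C=C[C@H](c1ccc(O[Si](C(C)C)(C(C)C)C(C)C)c(OC)c1)C#C[Si](C)(C)C | intermediate
9 | (S)-2-methoxy-4-(pent-1-en-4-yn-3-yl)phenol (same spatial arrangement as 8) | C=C[C@H](c1ccc(O)c(OC)c1)C#C | intermediate
10 | dilithium salt of 9, phenoxide and acetylide (formed in the flask, configuration of 9) | [Li+].[Li+].C=C[C@H](c1ccc([O-])c(OC)c1)C#[C-] | intermediate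
11 | dilithium (R)-3-(3-methoxy-4-oxidophenyl)pent-4-en-1-yn-1-olate (formed in the flask) | [Li+].[Li+].C=C[C@H](c1ccc([O-])c(OC)c1)C#C[O-] | intermediate
12 | (R)-triisopropyl{[3-(3-methoxy-4-(triisopropylsilyloxy)phenyl)pent-4-en-1-yn-1-yl]oxy}silane | C=C[C@H](c1ccc(O[Si](C(C)C)(C(C)C)C(C)C)c(OC)c1)C#CO[Si](C(C)C)(C(C)C)C(C)C | intermediate
13 | 3-ethoxycyclobut-2-en-1-one | CCOC1=CC(=O)C1 | starting material
14 | 3-ethoxybuta-1,3-dien-1-one, (1-ethoxyvinyl)ketene (formed in the flask) | C=C(OCC)C=C=O | intermediate
15 | 4-(1-ethoxyvinyl)-2-[(R)-1-Ar-allyl]-3-(triisopropylsilyloxy)cyclobut-2-en-1-one (formed in the flask, both C4 epimers) | C=C[C@H](c1ccc(O[Si](C(C)C)(C(C)C)C(C)C)c(OC)c1)C1=C(O[Si](C(C)C)(C(C)C)C(C)C)C(C(=C)OCC)C1=O | intermediate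
16 | (3E)-5-ethoxy-2-[(R)-1-Ar-allyl]-3-(triisopropylsilyloxy)hexa-1,3,5-trien-1-one (formed in the flask) | C=C[C@H](c1ccc(O[Si](C(C)C)(C(C)C)C(C)C)c(OC)c1)C(=C=O)/C(O[Si](C(C)C)(C(C)C)C(C)C)=C\C(=C)OCC | intermediate
17 | 5-ethoxy-2-[(R)-1-Ar-allyl]-3-(triisopropylsilyloxy)cyclohexa-2,4-dien-1-one (formed in the flask) | C=C[C@H](c1ccc(O[Si](C(C)C)(C(C)C)C(C)C)c(OC)c1)C1=C(O[Si](C(C)C)(C(C)C)C(C)C)C=C(OCC)CC1=O | intermediate
18 | (R)-5-ethoxy-2-[1-(3-methoxy-4-(triisopropylsilyloxy)phenyl)allyl]-3-(triisopropylsilyloxy)phenol | C=C[C@H](c1ccc(O[Si](C(C)C)(C(C)C)C(C)C)c(OC)c1)c1c(O)cc(OCC)cc1O[Si](C(C)C)(C(C)C)C(C)C | intermediate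
19 | (R)-5-ethoxy-2-(hydroxymethyl)-6-... phenol, i.e. 18 carrying CH2OH on the carbon between OH and OEt (magnesium-bound in the flask, neutral form drawn) | C=C[C@H](c1ccc(O[Si](C(C)C)(C(C)C)C(C)C)c(OC)c1)c1c(O)c(CO)c(OCC)cc1O[Si](C(C)C)(C(C)C)C(C)C | intermediate
20 | (R)-6-ethoxy-2-hydroxy-3-[1-(3-methoxy-4-(triisopropylsilyloxy)phenyl)allyl]-4-(triisopropylsilyloxy)benzaldehyde | C=C[C@H](c1ccc(O[Si](C(C)C)(C(C)C)C(C)C)c(OC)c1)c1c(O)c(C=O)c(OCC)cc1O[Si](C(C)C)(C(C)C)C(C)C | intermediate
21 | 1-[6-ethoxy-2-hydroxy-3-((R)-1-Ar-allyl)-4-(triisopropylsilyloxy)phenyl]-2-(methoxymethoxy)ethan-1-ol (both carbinol epimers) | C=C[C@H](c1ccc(O[Si](C(C)C)(C(C)C)C(C)C)c(OC)c1)c1c(O)c(C(O)COCOC)c(OCC)cc1O[Si](C(C)C)(C(C)C)C(C)C | intermediate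
22 | 1-[6-ethoxy-2-hydroxy-3-((R)-1-Ar-allyl)-4-(triisopropylsilyloxy)phenyl]-2-(methoxymethoxy)ethan-1-one | C=C[C@H](c1ccc(O[Si](C(C)C)(C(C)C)C(C)C)c(OC)c1)c1c(O)c(C(=O)COCOC)c(OCC)cc1O[Si](C(C)C)(C(C)C)C(C)C | intermediate
23 | dilithium phenoxide–enolate of 22 (formed in the flask) | [Li+].[Li+].C=C[C@H](c1ccc(O[Si](C(C)C)(C(C)C)C(C)C)c(OC)c1)c1c([O-])c(C([O-])=COCOC)c(OCC)cc1O[Si](C(C)C)(C(C)C)C(C)C | intermediate
24 | 1-[6-ethoxy-2-hydroxy-3-((R)-1-Ar-allyl)-4-(triisopropylsilyloxy)phenyl]-2-(methoxymethoxy)-3-phenylpropane-1,3-dione (C2 epimers and enol forms) | C=C[C@H](c1ccc(O[Si](C(C)C)(C(C)C)C(C)C)c(OC)c1)c1c(O)c(C(=O)C(OCOC)C(=O)c2ccccc2)c(OCC)cc1O[Si](C(C)C)(C(C)C)C(C)C | intermediate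
25 | 5-ethoxy-3-(methoxymethoxy)-8-[(R)-1-Ar-allyl]-2-phenyl-7-(triisopropylsilyloxy)-4H-chromen-4-one (formed in the flask) | C=C[C@H](c1ccc(O[Si](C(C)C)(C(C)C)C(C)C)c(OC)c1)c1c(O[Si](C(C)C)(C(C)C)C(C)C)cc(OCC)c2c(=O)c(OCOC)c(-c3ccccc3)oc12 | intermediate
26 | 5-ethoxy-3-hydroxy-8-[(R)-1-Ar-allyl]-2-phenyl-7-(triisopropylsilyloxy)-4H-chromen-4-one | C=C[C@H](c1ccc(O[Si](C(C)C)(C(C)C)C(C)C)c(OC)c1)c1c(O[Si](C(C)C)(C(C)C)C(C)C)cc(OCC)c2c(=O)c(O)c(-c3ccccc3)oc12 | intermediate
27 | 3,5-dihydroxy-8-[(R)-1-Ar-allyl]-2-phenyl-7-(triisopropylsilyloxy)-4H-chromen-4-one | C=C[C@H](c1ccc(O[Si](C(C)C)(C(C)C)C(C)C)c(OC)c1)c1c(O[Si](C(C)C)(C(C)C)C(C)C)cc(O)c2c(=O)c(O)c(-c3ccccc3)oc12 | intermediate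
28 | 3,5,7-trihydroxy-8-[(R)-1-(4-hydroxy-3-methoxyphenyl)allyl]-2-phenyl-4H-chromen-4-one (CNP0417789.1) | C=C[C@H](c1ccc(O)c(OC)c1)c1c(O)cc(O)c2c(=O)c(O)c(-c3ccccc3)oc12 | target

**Step count and risks**
Total step count: 14. Longest linear sequence: 13 steps (1, 2, 4–14, from vanillin); step 3 is a one-step side branch.

The three steps most likely to fail:

Step 7. The cyclobutenone is a vinylogous ester, and its 4π opening may need temperatures at which the siloxyalkyne is consumed by 1,3-silyl migration to a silylketene, so that ketene and ynol ether never meet. The fallback sets out from 12 and rejoins the route at 15; it generates the same ketene 14 at room temperature by 1,4-dehydrochlorination instead of by electrocyclic opening. Commercial ethyl (E)-3-ethoxybut-2-enoate is saponified with KOH to potassium (E)-3-ethoxybut-2-enoate F1, which oxalyl chloride converts into (E)-3-ethoxybut-2-enoyl chloride F2. F2 is added slowly to 12 and i-Pr2NEt in CH2Cl2, so that the ketene is captured as it forms to give cyclobutenone 15, which is then heated alone in toluene to 18.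

Step 4. The electron-rich carbinol may ionise without the metal, so that alkynyl transfer runs through a free cation with loss of enantiocontrol and of the branched regiochemistry. The fallback sets out from 2 and rejoins the route at 8; it sets the stereocentre by a copper-catalysed SN2′ substitution under non-acidic conditions. Horner–Wadsworth–Emmons olefination of 2 with triethyl phosphonoacetate gives ethyl (E)-3-Ar-acrylate F3, DIBAL-H reduces it to (E)-3-Ar-prop-2-en-1-ol F4, and diethyl chlorophosphate gives diethyl (E)-3-Ar-allyl phosphate F5. A chiral N-heterocyclic-carbene–copper catalyst, in the enantiomeric form that gives the (R) product, then couples F5 γ-selectively with diisobutyl[(trimethylsilyl)ethynyl]aluminium F6 (made from 4 and DIBAL-H with catalytic Et3N) to give 8.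

Step 9. The alkyllithium may abstract the methine proton, or the o-hydroxybenzylic alcohol may be lost through o-quinone methide formation before it can be oxidised. The fallback sets out from 20 and rejoins the route at 22; it uses the aldehyde carbon as the nucleophile instead. An N-heterocyclic-carbene-catalysed cross-acyloin reaction of 20 with paraformaldehyde (thiazolium salt, i-Pr2NEt, THF) would give 1-[6-ethoxy-2-hydroxy-3-((R)-1-Ar-allyl)-4-(triisopropylsilyloxy)phenyl]-2-hydroxyethan-1-one F7 with neither an organolithium nor a benzylic alcohol on the way. MOMCl and i-Pr2NEt then etherify its primary hydroxyl, the chelated and flanked phenol staying free, to give 22.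

**Further compounds**
F1 | step 7 | potassium (E)-3-ethoxybut-2-enoate | CCO/C(C)=C/C(=O)[O-].[K+]
F2 | step 7 | (E)-3-ethoxybut-2-enoyl chloride | CCO/C(C)=C/C(=O)Cl
F3 | step 4 | ethyl (E)-3-[3-methoxy-4-(triisopropylsilyloxy)phenyl]acrylate | CCOC(=O)/C=C/c1ccc(O[Si](C(C)C)(C(C)C)C(C)C)c(OC)c1
F4 | step 4 | (E)-3-[3-methoxy-4-(triisopropylsilyloxy)phenyl]prop-2-en-1-ol | OC/C=C/c1ccc(O[Si](C(C)C)(C(C)C)C(C)C)c(OC)c1
F5 | step 4 | diethyl (E)-3-[3-methoxy-4-(triisopropylsilyloxy)phenyl]allyl phosphate | CCOP(=O)(OCC)OC/C=C/c1ccc(O[Si](C(C)C)(C(C)C)C(C)C)c(OC)c1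
F6 | step 4 | diisobutyl[(trimethylsilyl)ethynyl]aluminium | CC(C)C[Al](CC(C)C)C#C[Si](C)(C)C
F7 | step 9 | 1-[6-ethoxy-2-hydroxy-3-((R)-1-Ar-allyl)-4-(triisopropylsilyloxy)phenyl]-2-hydroxyethan-1-one | C=C[C@H](c1ccc(O[Si](C(C)C)(C(C)C)C(C)C)c(OC)c1)c1c(O)c(C(=O)CO)c(OCC)cc1O[Si](C(C)C)(C(C)C)C(C)C
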